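The runs are calculated with constants of no real substance; noise was put on by code.

The trap is to read the levelling of Sunday's run as a rate: its complex with three exchanged goes from 37.3 % at 2.00 d to 39.7 % at 4.00 d, which looks like a slow step but may simply be ligand consumed from a charge of 0.12 M.

| flask | starting complex | incoming ligand | protic impurity | remark | time |
|---|---|---|---|---|---|
| Thursday's | 0.050 M | 0.024 M | 0.010 M | run made earlier |  |
| Tuesday's | 0.050 M | 0.056 M | 0.010 M | run made earlier |  |
| Sunday's | 0.050 M | 0.12 M | 0.010 M | run made earlier |  |
| autumn | 0.050 M | 0.0250 M | 0.0100 M |  | 4.0 d |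
| dawn | 0.050 M | 0.0750 M | 0.0100 M |  | 4.0 d |
| spring | 0.050 M | 0.150 M | 0.0100 M |  | 4.0 d |

| run | time / d | complex with four exchanged / % | complex with three exchanged / % |
|---|---|---|---|
| Thursday's | 0.333 | 0.3 | 0.5 |
| Thursday's | 1.04 | 0 | 0.1 |
| Thursday's | 1.67 | 0.1 | 0.6 |
| Thursday's | 3.00 | 0.6 | 1.2 |
| Thursday's | 4.00 | 0.3 | 0.9 |
| Tuesday's | 0.333 | 0 | 1.3 |
| Tuesday's | 1.04 | 0.5 | 5.8 |
| Tuesday's | 1.67 | 0 | 7.1 |
| Tuesday's | 3.00 | 0.3 | 8.5 |
| Tuesday's | 4.00 | 0.2 | 9.4 |
| Sunday's | 0.333 | 0 | 9.0 |
| Sunday's | 0.625 | 1.7 | 19.8 |
| Sunday's | 1.04 | 3.5 | 29.7 |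
| Sunday's | 2.00 | 5.6 | 37.3 |
| Sunday's | 4.00 | 5.2 | 39.7 |

(standard deviation of a reading: 0.5 percentage points)



- final complex with four exchanged, as a percentage of the starting complex charged, for each flask in turn (autumn, dawn, spring)

For your quick number, I would treat incoming ligand as the limiting reagent, assume the protic impurity takes its own amount of it, and count what remains per complex: (c incoming ligand − c protic impurity) / c starting complex. For dawn that gives 1.30, the ligand budget, against 0.300 for autumn and 2.80 for spring. The earlier runs have budgets of 0.280, 0.920 and 2.20, and they end with 0.3 %, 0.2 % and 5.2 % of complex with four exchanged.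

So my own reckoning gives brackets, not points. Autumn sits beside Thursday's run, where readings are lost in a scatter of 0.5 percentage points. Dawn's budget is larger than Tuesday's and smaller than Sunday's, so its yield belongs between theirs. Spring's budget is larger than Sunday's, so its yield belongs above 5.2 %.

The forecast gives 0.1 %, 1.2 % and 12 %, taking Sunday's plateau to suggest that “the ligand is exhausted rather than the reaction being slow”.

The flasks give 0.0200 %, 1.11 % and 15.9 %.

    starting complex + incoming ligand → leaving ligand + complex with one exchanged (k = 1.50 /M/h)
    complex with one exchanged + incoming ligand → leaving ligand + complex with two exchanged (k = 2.00 /M/h)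
    complex with two exchanged + incoming ligand → leaving ligand + complex with three exchanged (k = 1.30 /M/h)
    complex with three exchanged + incoming ligand ⇌ leaving ligand + complex with four exchanged (K = 0.790, k = 0.270 /M/h)
    protic impurity + incoming ligand → quenched reagent (k = 1.20 /M/h)
    crystals ⇌ leaving ligand, rate k6*(cs6 - [leaving ligand]) while solid is left; crystals form when [leaving ligand] > cs6 (solubility = 1.90 mM, k = 8.00 /h)

Consumption of incoming ligand holds dawn's complex with four exchanged at 1.11 %, against 73.2 % in the same flask with that consumption taken away. Dawn's uptake is 1.37 equiv on a budget of 1.30; quenched reagent stands at 0.00657 M from 0.0100 M of impurity charged, and using that amount instead gives 1.37. In spring, a budget of 2.80 meets an uptake of 2.76, with 1.8 % of the incoming ligand still left at 4.00 d.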